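The constants used here are invented; the flask was simulated.

Z.D is paid for in D, so the quick number depends on how much D reaches Z before its other partners take it.

all flasks: D 0.350 M; E 0.250 M; time 2.5 d
- south-west: Q 0.060 M
- east: Q 0.12 M
- north-west: Q 0.25 M
- south-east: Q 0.50 M
- south: Q 1.0 M

    Q ⇌ Z, rate k1*(cs1 - [Z]) while solid is left; crystals form when [Z] > cs1 (cs1 = 0.32 M, k1 = 4.7 /h)
    Z + D → Z.D (k2 = 0.26 /M/h)
    D → G (k3 = 0.20 /h)
    2 D → D2 (k4 = 0.077 /M/h)
    D + E → D.E (k5 = 6.9 /M/h)

- [Z.D] at the end for south-west, east, north-west, south-east, south, in this order
- the course of these numbers from the first flask to the last (hardly changes / falls all the way / rises all the way / rises, then falls / falls, then rises)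

- a step written with two of one species runs at k times the square of its concentration and takes two of it each time
- as a solid, counted per litre of solution: Q
- at the start none of Q is in solution
- "hardly changes" means that all values lie within two and a half points (for a concentration: within two and a half percent of the largest)
- a step back or a flat step of under half a percent of the largest counts as no turn
- run time (south-west): 2.5 d

The hunch that a bigger charge of Q keeps paying holds up to the solubility, and the south flask shows the reckoning. At the start in south-west, with the same charges of D and E, E uses D 8.6 times as fast as the step to G does. So E can be treated as served first: reckoned as if it took D mole for mole up to its charge of 0.250 M, it leaves 0.100 M of the 0.350 M of D.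

In south, the 1.0 M of Q stands above the solubility of 0.32 M. Dissolved Z climbs towards the solubility with a time of 0.213 h, shorter than the 0.40 h half-life of D against E, reckoned for south-west with the same charges of D and E, so in south Z is taken at 0.32 M throughout. The leftover D then has two main exits: towards Z at 0.0832 /h and towards G at 0.20 /h. The step to D2, at 0.0154 /h, is slower than the step to G and is dropped.

The quantity to carry is the product share (a selectivity), the rate towards Z divided by the sum of the rates towards Z and G. It comes to 29.4 % in south, so the reckoning gives 0.0294 M of Z.D there. South-east, with 0.50 M of Q, also stands above the solubility, so the reckoning gives it the same share. South-west, east and north-west are charged with Q below the solubility, so there Z is taken at the charge of Q, and the share reckoned for each is smaller.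

The forecast reads 0.0066 M, 0.0128 M, 0.023 M, 0.029 M and 0.029 M, a course that rises all the way, on the grounds that “the yield rises with Q and then levels off at the top two loads”.

The simulation gives 0.00682 M, 0.0128 M, 0.0234 M, 0.0284 M and 0.0284 M, a course that rises all the way. In south, 65.2 % of the Q charged is still solid at the end. South-west starts with 0.060 M of Q, below the solubility, and holds 0 % of it as solid at 2.50 d. Its product share, with Z taken at the full charge, is 7.24 %, and that share of the 0.100 M of leftover D comes to 0.00724 M, against the 0.00682 M of Z.D that south-west holds at the end.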